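**Plan**

1. Cuts: (i) the bond from the quaternary carbon to the E-alkene, made by an SN2′ allylic substitution that joins a ring-bearing allylic phosphate to a C17 alkyne; (ii) the chain C–C bonds of the alkyne, made by boron 1,2-shifts; (iii) in the ring, the bonds C(=CH2)–CH(side chain) and CH2–CH(CH3), made together.
2. Enabling feature: the two ring stereocentres, CH(side chain) and CH(CH3), lie on either side of the C(CH3)2 carbon. A temporary two-carbon (etheno) bridge between them turns the ring into the six-membered ring of a bicyclo[3.2.1]octa-2,6-diene: bridgeheads = the two stereocentres, one-carbon bridge = C(CH3)2, three-carbon bridge = C(=CH2)–CH2–CH2. A vinylcarbenoid and 1,5,5-trimethylcyclopentadiene assemble this bicycle in one formal [4+3] event, and the carbenoid's ester carbon later becomes the =CH2 carbon.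
3. Forward order: bicycle (step 4), then ozonolysis of the bridge. The bridge carbon on the CH centre becomes the first side-chain carbon; the one on the C(CH3) centre leaves as CO with retention. Then B-alkyl Suzuki coupling, reductive transposition to the exocyclic alkene, and phosphate formation. The alkyne is built separately by iterative boronic ester homologation, and the halves are joined in the last step.
4. Stereochemistry: both ring centres come from the chiral dirhodium catalyst (cis bridge plus retentive decarbonylation gives the trans ring). The four chain methyl centres come from sparteine-controlled lithiated benzoate. The quaternary centre comes from a chiral NHC–copper catalyst. Both E-alkenes come from syn hydrometallation.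

Key step: step 4

Assumption: in step 4 the named catalyst antipode is taken to give the configuration drawn; if the opposite sense were found, the mirror-image catalyst would be used with no other change. Step 23 calls for the catalyst antipode that gives the configuration drawn.

**Route**

Step 1
Reactants: 1 2,2-dimethylcyclopentan-1-one
Product: 3 5,5-dimethylcyclopent-2-en-1-one, via silyl enol ether 2 (not isolated)
Conditions: LDA (LiN(i-Pr)2), THF, −78 °C; Me3SiCl; then Pd(OAc)2 (10 mol %), O2 (1 atm), DMSO, 25 °C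
Reagents that add atoms: none
Why: Saegusa–Ito oxidation; the enolate can form only on the CH2 side because the other α-carbon is quaternary, and palladium diacetate (reoxidised by O2) dehydrosilylates the enol ether to the enone.

Step 2
Reactants: 3 5,5-dimethylcyclopent-2-en-1-one
Product: 5 1,5,5-trimethylcyclopenta-1,3-diene, via allylic alcohol 4 (not isolated)
Conditions: MeLi, Et2O, −78 → 0 °C; H2O; then p-TsOH·H2O (5 mol %), pentane, 25 °C
Reagents that add atoms: methyllithium, [Li]C
Why: 1,2-addition to the enone followed by acid-catalysed E1 dehydration through the allyl cation gives the endocyclic diene, which cannot isomerise by 1,5-hydrogen shift because its sp3 ring carbon bears no hydrogen.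

Step 3
Reactants: 6 methyl but-3-enoate
Product: 7 methyl 2-diazobut-3-enoate
Conditions: p-ABSA, DBU, MeCN, 0 °C; kept cold and used at once as a pentane solution
Reagents that add atoms: 4-acetamidobenzenesulfonyl azide (p-ABSA), CC(=O)Nc1ccc(cc1)S(=O)(=O)N=[N+]=[N-]
Why: Regitz diazo transfer; DBU forms the dienolate of the doubly activated CH2 group, which attacks the sulfonyl azide at its α-carbon and releases the sulfonamide.

Step 4
Reactants: 5 1,5,5-trimethylcyclopenta-1,3-diene; 7 methyl 2-diazobut-3-enoate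
Product: 9 methyl (1R,5S)-5,8,8-trimethylbicyclo[3.2.1]octa-2,6-diene-2-carboxylate, via divinylcyclopropane 8 (not isolated)
Conditions: Rh2(S-DOSP)4 [dirhodium tetrakis((S)-N-(4-dodecylbenzenesulfonyl)prolinate)] (1 mol %), 5 (4 equiv), slow addition of 7, pentane, −78 → 25 °C
Reagents that add atoms: none
Why: The dirhodium catalyst turns 7 into a donor/acceptor vinylcarbenoid that cyclopropanates the disubstituted double bond of 5 (concerted, asynchronous [2+1] closure of the three-membered ring) to give the cis-divinylcyclopropane 8 with the vinyl group endo; 8 then undergoes a [3,3]-sigmatropic (Cope) shift through a boat transition state, which closes the six-membered ring by joining the vinyl terminus to the methyl-bearing diene carbon while the strained cyclopropane bond opens. The closest known reaction type is the tandem cyclopropanation/Cope rearrangement (formal [4+3] cycloaddition) of vinyldiazoacetates with cyclopentadienes under chiral dirhodium prolinate catalysis. Bridgehead C1 of 9 is set by the catalyst, which selects the carbenoid and alkene faces in the cyclopropanation, and bridgehead C5 of 9 is set in the stereospecific Cope step, where the etheno bridge forces it cis to C1. Three selectivities are needed: attack at the disubstituted rather than the trisubstituted double bond of 5 (secured by the steric demand of this carbenoid class and by the methyl group on the diene), endo placement of the vinyl group (inherent in donor/acceptor carbenoids, ester trans to the ring), and enantioselectivity (catalyst); the two faces of 5 are equivalent because its sp3 carbon carries two methyl groups. The ester-bearing carbon thus ends next to the hydrogen-bearing bridgehead and the new CH2 next to the methyl-bearing bridgehead, which is the connectivity of the target ring.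

Step 5
Reactants: 9 methyl (1R,5S)-5,8,8-trimethylbicyclo[3.2.1]octa-2,6-diene-2-carboxylate
Product: 11 methyl (4R,6R)-4,6-diformyl-4,5,5-trimethylcyclohex-1-ene-1-carboxylate, via ozonide 10 (not isolated)
Conditions: O3 (1 equiv, indicator end point), CH2Cl2, −78 °C; then PPh3, −78 → 0 °C; used without delay
Reagents that add atoms: ozone, [O-][O+]=O
Why: Ozonolysis with reductive work-up; ozone attacks the strained, electron-rich etheno bridge much faster than the electron-poor enoate, and the two formyl groups stand cis because they come from one bridge.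

Step 6
Reactants: 11 methyl (4R,6R)-4,6-diformyl-4,5,5-trimethylcyclohex-1-ene-1-carboxylate
Product: 12 methyl (4R,6R)-6-ethenyl-4-formyl-4,5,5-trimethylcyclohex-1-ene-1-carboxylate
Conditions: CH2I2 (1.1 equiv), Zn, Ti(OiPr)4, THF, 0 °C
Reagents that add atoms: diiodomethane, ICI
Why: Takai methylenation; the non-basic zinc/titanium reagent reacts at the formyl group on the CH carbon and spares the far more hindered formyl group on the quaternary carbon, without epimerising the α-stereocentre.

Step 7
Reactants: 12 methyl (4R,6R)-6-ethenyl-4-formyl-4,5,5-trimethylcyclohex-1-ene-1-carboxylate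
Product: 13 methyl (4S,6R)-6-ethenyl-4,5,5-trimethylcyclohex-1-ene-1-carboxylate
Conditions: RhCl(PPh3)3 (1.1 equiv), PhCN, 130 °C
Reagents that add atoms: none
Why: Tsuji–Wilkinson decarbonylation; oxidative addition of the formyl C–H bond, CO extrusion and C–H reductive elimination replace CHO by H with retention, so the hydrogen stands where the bridge was and the methyl group ends trans to the vinyl-bearing centre.

Step 8
Reactants: 14 but-2-yn-1-ol
Product: 15 tert-butyl(but-2-yn-1-yloxy)dimethylsilane
Conditions: t-BuMe2SiCl, imidazole, CH2Cl2, 25 °C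
Reagents that add atoms: tert-butyldimethylsilyl chloride, CC(C)(C)[Si](C)(C)Cl
Why: Standard silylation of a primary alcohol, which protects the oxygen through the later hydride and Mitsunobu steps.

Step 9
Reactants: 15 tert-butyl(but-2-yn-1-yloxy)dimethylsilane
Product: 17 (E)-tert-butyl[(3-iodobut-2-en-1-yl)oxy]dimethylsilane, via alkenylzirconocene chloride 16 (not isolated)
Conditions: Cp2Zr(H)Cl (2 equiv), THF, 50 °C; then I2, 0 °C
Reagents that add atoms: iodine, II
Why: Hydrozirconation–iodination; syn addition of Zr–H, equilibrated by excess reagent to place zirconium on the methyl-bearing carbon, then iodinolysis with retention gives the E-iodide.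

Step 10
Reactants: 13 methyl (4S,6R)-6-ethenyl-4,5,5-trimethylcyclohex-1-ene-1-carboxylate; 17 (E)-tert-butyl[(3-iodobut-2-en-1-yl)oxy]dimethylsilane
Product: 19 methyl (4S,6R)-6-[(3E)-5-(tert-butyldimethylsilyloxy)-3-methylpent-3-en-1-yl]-4,5,5-trimethylcyclohex-1-ene-1-carboxylate, via B-alkyl-9-BBN 18 (not isolated)
Conditions: 9-BBN, THF, 25 → 45 °C; then 17, Pd(dppf)Cl2 (5 mol %), AsPh3, Cs2CO3, DMF/H2O, 25 °C
Reagents that add atoms: none
Why: 9-BBN adds anti-Markovnikov to the monosubstituted vinyl group only (the enoate alkene is inert), and B-alkyl Suzuki–Miyaura coupling joins the primary alkylborane to the vinyl iodide with retention of the E geometry.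

Step 11
Reactants: 19 methyl (4S,6R)-6-[(3E)-5-(tert-butyldimethylsilyloxy)-3-methylpent-3-en-1-yl]-4,5,5-trimethylcyclohex-1-ene-1-carboxylate
Product: 20 [(4S,6R)-6-[(3E)-5-(tert-butyldimethylsilyloxy)-3-methylpent-3-en-1-yl]-4,5,5-trimethylcyclohex-1-en-1-yl]methanol
Conditions: i-Bu2AlH (2.5 equiv), CH2Cl2, −78 °C; Rochelle salt
Reagents that add atoms: none
Why: 1,2-reduction of the conjugated ester by diisobutylaluminium hydride gives the primary allylic alcohol; the silyl ether and the alkenes are inert.

Step 12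
Reactants: 20 [(4S,6R)-6-[(3E)-5-(tert-butyldimethylsilyloxy)-3-methylpent-3-en-1-yl]-4,5,5-trimethylcyclohex-1-en-1-yl]methanol
Product: 22 tert-butyldimethyl{[(2E)-3-methyl-5-[(1S,5S)-5,6,6-trimethyl-2-methylidenecyclohexyl]pent-2-en-1-yl]oxy}silane, via allylic diazene 21 (not isolated)
Conditions: 2-nitrobenzenesulfonylhydrazide (NBSH), PPh3, DEAD, N-methylmorpholine, −30 °C; then 25 °C
Reagents that add atoms: none
Why: Myers reductive 1,3-transposition; Mitsunobu substitution by the sulfonylhydrazide, loss of sulfinic acid and retro-ene extrusion of N2 deliver hydrogen to the ring =CH carbon and move the double bond to the exocyclic position, leaving the neighbouring stereocentre untouched.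

Step 13
Reactants: 22 tert-butyldimethyl{[(2E)-3-methyl-5-[(1S,5S)-5,6,6-trimethyl-2-methylidenecyclohexyl]pent-2-en-1-yl]oxy}silane
Product: 23 (2E)-3-methyl-5-[(1S,5S)-5,6,6-trimethyl-2-methylidenecyclohexyl]pent-2-en-1-ol
Conditions: Bu4NF, THF, 0 → 25 °C
Reagents that add atoms: none
Why: Fluoride-induced desilylation, driven by the Si–F bond, frees the allylic alcohol.

Step 14
Reactants: 23 (2E)-3-methyl-5-[(1S,5S)-5,6,6-trimethyl-2-methylidenecyclohexyl]pent-2-en-1-ol
Product: 24 diethyl (2E)-3-methyl-5-[(1S,5S)-5,6,6-trimethyl-2-methylidenecyclohexyl]pent-2-en-1-yl phosphate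
Conditions: (EtO)2P(O)Cl, Et3N, DMAP (cat.), CH2Cl2, 0 °C
Reagents that add atoms: diethyl chlorophosphate, CCOP(Cl)(=O)OCC
Why: O-Phosphorylation of the primary allylic alcohol gives the leaving group needed for copper-catalysed SN2′ substitution.

Step 15
Reactants: 25 4,4,5,5-tetramethyl-2-(propan-2-yl)-1,3,2-dioxaborolane
Product: 27 4,4,5,5-tetramethyl-2-[(2S)-3-methylbutan-2-yl]-1,3,2-dioxaborolane, via lithium boronate 26 (not isolated)
Conditions: ethyl 2,4,6-triisopropylbenzoate, s-BuLi, (+)-sparteine, Et2O, −78 °C; then 25; then 35 °C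
Reagents that add atoms: ethyl 2,4,6-triisopropylbenzoate, CCOC(=O)c1c(C(C)C)cc(C(C)C)cc1C(C)C
Why: Lithiation–borylation; sparteine-directed deprotonation gives the configurationally stable (R)-lithiated benzoate, boron captures it with retention, and anti-periplanar 1,2-migration of isopropyl with loss of the benzoate inverts the carbenoid carbon, setting the first methyl stereocentre under reagent control.

Step 16
Reactants: 27 4,4,5,5-tetramethyl-2-[(2S)-3-methylbutan-2-yl]-1,3,2-dioxaborolane
Product: 29 2-[(3R)-3,4-dimethylpentyl]-4,4,5,5-tetramethyl-1,3,2-dioxaborolane, via mono-homologated boronic ester 28 (not isolated)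
Conditions: ICH2Cl, n-BuLi, Et2O, −78 → 25 °C; the same operation repeated once in the flask
Reagents that add atoms: chloroiodomethane, ClCI
Why: Matteson homologation; chloromethyllithium adds to boron and the alkyl group migrates with loss of chloride and retention at the migrating stereocentre, two insertions giving the CH2CH2 spacer.

Step 17
Reactants: 29 2-[(3R)-3,4-dimethylpentyl]-4,4,5,5-tetramethyl-1,3,2-dioxaborolane
Product: 31 2-[(2S,5R)-5,6-dimethylheptan-2-yl]-4,4,5,5-tetramethyl-1,3,2-dioxaborolane, via lithium boronate 30 (not isolated)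
Conditions: ethyl 2,4,6-triisopropylbenzoate, s-BuLi, (+)-sparteine, Et2O, −78 °C; then 29; then 35 °C
Reagents that add atoms: ethyl 2,4,6-triisopropylbenzoate, CCOC(=O)c1c(C(C)C)cc(C(C)C)cc1C(C)C
Why: Lithiation–borylation as in step 15; the new methyl stereocentre is set by the (R)-carbenoid alone (retention at boron capture, inversion in the 1,2-shift), independent of the remote centre.

Step 18
Reactants: 31 2-[(2S,5R)-5,6-dimethylheptan-2-yl]-4,4,5,5-tetramethyl-1,3,2-dioxaborolane
Product: 33 4,4,5,5-tetramethyl-2-[(2S,3S,6R)-3,6,7-trimethyloctan-2-yl]-1,3,2-dioxaborolane, via lithium boronate 32 (not isolated)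
Conditions: ethyl 2,4,6-triisopropylbenzoate, s-BuLi, (+)-sparteine, Et2O, −78 °C; then 31; then 35 °C
Reagents that add atoms: ethyl 2,4,6-triisopropylbenzoate, CCOC(=O)c1c(C(C)C)cc(C(C)C)cc1C(C)C
Why: Lithiation–borylation on a secondary boronic ester; the migrating centre keeps its configuration and the same (R)-carbenoid sets the adjacent centre, which gives the anti vicinal dimethyl pair under reagent control.

Step 19
Reactants: 33 4,4,5,5-tetramethyl-2-[(2S,3S,6R)-3,6,7-trimethyloctan-2-yl]-1,3,2-dioxaborolane
Product: 35 4,4,5,5-tetramethyl-2-[(3R,4S,7R)-3,4,7,8-tetramethylnonyl]-1,3,2-dioxaborolane, via mono-homologated boronic ester 34 (not isolated)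
Conditions: ICH2Cl, n-BuLi, Et2O, −78 → 25 °C; the same operation repeated once in the flask
Reagents that add atoms: chloroiodomethane, ClCI
Why: Two Matteson homologations with retention at the migrating carbon install the second CH2CH2 spacer.

Step 20
Reactants: 35 4,4,5,5-tetramethyl-2-[(3R,4S,7R)-3,4,7,8-tetramethylnonyl]-1,3,2-dioxaborolane
Product: 37 4,4,5,5-tetramethyl-2-[(2R,5R,6S,9R)-5,6,9,10-tetramethylundecan-2-yl]-1,3,2-dioxaborolane, via lithium boronate 36 (not isolated)
Conditions: ethyl 2,4,6-triisopropylbenzoate, s-BuLi, (−)-sparteine, Et2O, −78 °C; then 35; then 35 °C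
Reagents that add atoms: ethyl 2,4,6-triisopropylbenzoate, CCOC(=O)c1c(C(C)C)cc(C(C)C)cc1C(C)C
Why: Lithiation–borylation with the enantiomeric (S)-carbenoid from (−)-sparteine sets the last methyl stereocentre in the opposite spatial sense, again under reagent control.

Step 21
Reactants: 37 4,4,5,5-tetramethyl-2-[(2R,5R,6S,9R)-5,6,9,10-tetramethylundecan-2-yl]-1,3,2-dioxaborolane
Product: 39 (3R,6R,7S,10R)-3,6,7,10,11-pentamethyldodec-1-en-2-yl N,N-diisopropylcarbamate, via lithium vinylboronate 38 (not isolated)
Conditions: ethenyl N,N-diisopropylcarbamate, LDA, THF, −78 °C; then 37; then I2; NaOMe, MeOH, −78 → 25 °C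
Reagents that add atoms: ethenyl N,N-diisopropylcarbamate, C=COC(=O)N(C(C)C)C(C)C
Why: Zweifel-type coupling; the α-lithiated vinyl carbamate adds to boron, iodine triggers 1,2-migration of the secondary alkyl group with retention, and methoxide-induced anti elimination of boron and iodide gives the 1-substituted vinyl carbamate.

Step 22
Reactants: 39 (3R,6R,7S,10R)-3,6,7,10,11-pentamethyldodec-1-en-2-yl N,N-diisopropylcarbamate
Product: 40 (3R,6R,7S,10R)-3,6,7,10,11-pentamethyldodec-1-yne
Conditions: LDA (3 equiv), THF, −78 → 0 °C; H2O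
Reagents that add atoms: none
Why: Base-induced elimination; vinylic deprotonation and loss of lithium carbamate give the lithium acetylide, and the propargylic stereocentre is not deprotonated under these conditions.

Step 23
Reactants: 40 (3R,6R,7S,10R)-3,6,7,10,11-pentamethyldodec-1-yne; 24 diethyl (2E)-3-methyl-5-[(1S,5S)-5,6,6-trimethyl-2-methylidenecyclohexyl]pent-2-en-1-yl phosphate
Product: 42 (3S,4E,6R,9R,10S,13R)-3,6,9,10,13,14-hexamethyl-3-{2-[(1S,5S)-5,6,6-trimethyl-2-methylidenecyclohexyl]ethyl}pentadeca-1,4-diene, via alkenylalane 41 (not isolated)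
Conditions: 40 (1.5 equiv), i-Bu2AlH, hexane, 55 °C; then 24, CuCl2·2H2O (5 mol %), chiral sulfonate-bearing imidazolinium salt (NHC precursor, 5.5 mol %), THF, −15 °C
Reagents that add atoms: none
Why: Syn hydroalumination gives the E-alkenylalane, and NHC–copper-catalysed enantioselective SN2′ allylic substitution transfers the alkenyl group (in preference to isobutyl) to the methyl-bearing carbon of the E-allylic phosphate, so the quaternary stereocentre is set by the chiral ligand, the vinyl group is unveiled and the E geometry is retained.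

**Compound list**

1 | 2,2-dimethylcyclopentan-1-one | CC1(C)CCCC1=O | starting material
2 | [(5,5-dimethylcyclopent-1-en-1-yl)oxy]trimethylsilane | CC1(C)CCC=C1O[Si](C)(C)C | intermediate (not isolated)
3 | 5,5-dimethylcyclopent-2-en-1-one | CC1(C)CC=CC1=O | intermediate
4 | 1,5,5-trimethylcyclopent-2-en-1-ol (racemic) | CC1(O)C=CCC1(C)C | intermediate (not isolated)
5 | 1,5,5-trimethylcyclopenta-1,3-diene | CC1=CC=CC1(C)C | intermediate
6 | methyl but-3-enoate | COC(=O)CC=C | starting material
7 | methyl 2-diazobut-3-enoate | COC(=O)C(=[N+]=[N-])C=C | intermediate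
8 | methyl (1R,5R,6S)-6-ethenyl-3,4,4-trimethylbicyclo[3.1.0]hex-2-ene-6-carboxylate (vinyl endo) | COC(=O)[C@@]1(C=C)[C@@H]2C=C(C)C(C)(C)[C@H]12 | intermediate (not isolated)
9 | methyl (1R,5S)-5,8,8-trimethylbicyclo[3.2.1]octa-2,6-diene-2-carboxylate | COC(=O)C1=CC[C@@]2(C)C=C[C@@H]1C2(C)C | intermediate
10 | secondary ozonide of 9 at the etheno bridge (both orientations of the trioxolane) | COC(=O)C1=CC[C@@]2(C)C3OOC(O3)[C@@H]1C2(C)C | intermediate (not isolated)
11 | methyl (4R,6R)-4,6-diformyl-4,5,5-trimethylcyclohex-1-ene-1-carboxylate | COC(=O)C1=CC[C@@](C)(C=O)C(C)(C)[C@H]1C=O | intermediate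
12 | methyl (4R,6R)-6-ethenyl-4-formyl-4,5,5-trimethylcyclohex-1-ene-1-carboxylate | COC(=O)C1=CC[C@@](C)(C=O)C(C)(C)[C@H]1C=C | intermediate
13 | methyl (4S,6R)-6-ethenyl-4,5,5-trimethylcyclohex-1-ene-1-carboxylate | COC(=O)C1=CC[C@H](C)C(C)(C)[C@H]1C=C | intermediate
14 | but-2-yn-1-ol | CC#CCO | starting material
15 | tert-butyl(but-2-yn-1-yloxy)dimethylsilane | CC#CCO[Si](C)(C)C(C)(C)C | intermediate
16 | [(E)-4-(tert-butyldimethylsilyloxy)but-2-en-2-yl]chlorobis(cyclopentadienyl)zirconium | C/C(=C\CO[Si](C)(C)C(C)(C)C)[Zr](Cl)(C1C=CC=C1)C1C=CC=C1 | intermediate (not isolated)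
17 | (E)-tert-butyl[(3-iodobut-2-en-1-yl)oxy]dimethylsilane | C/C(I)=C\CO[Si](C)(C)C(C)(C)C | intermediate
18 | methyl (4S,6R)-6-[2-(9-borabicyclo[3.3.1]nonan-9-yl)ethyl]-4,5,5-trimethylcyclohex-1-ene-1-carboxylate | COC(=O)C1=CC[C@H](C)C(C)(C)[C@H]1CCB1C2CCCC1CCC2 | intermediate (not isolated)
19 | methyl (4S,6R)-6-[(3E)-5-(tert-butyldimethylsilyloxy)-3-methylpent-3-en-1-yl]-4,5,5-trimethylcyclohex-1-ene-1-carboxylate | COC(=O)C1=CC[C@H](C)C(C)(C)[C@H]1CC/C(C)=C/CO[Si](C)(C)C(C)(C)C | intermediate
20 | [(4S,6R)-6-[(3E)-5-(tert-butyldimethylsilyloxy)-3-methylpent-3-en-1-yl]-4,5,5-trimethylcyclohex-1-en-1-yl]methanol | OCC1=CC[C@H](C)C(C)(C)[C@H]1CC/C(C)=C/CO[Si](C)(C)C(C)(C)C | intermediate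
21 | allylic monoalkyl diazene derived from 20 (N=NH in place of OH) | N=NCC1=CC[C@H](C)C(C)(C)[C@H]1CC/C(C)=C/CO[Si](C)(C)C(C)(C)C | intermediate (not isolated)
22 | tert-butyldimethyl{[(2E)-3-methyl-5-[(1S,5S)-5,6,6-trimethyl-2-methylidenecyclohexyl]pent-2-en-1-yl]oxy}silane | C=C1CC[C@H](C)C(C)(C)[C@H]1CC/C(C)=C/CO[Si](C)(C)C(C)(C)C | intermediate
23 | (2E)-3-methyl-5-[(1S,5S)-5,6,6-trimethyl-2-methylidenecyclohexyl]pent-2-en-1-ol | C=C1CC[C@H](C)C(C)(C)[C@H]1CC/C(C)=C/CO | intermediate
24 | diethyl (2E)-3-methyl-5-[(1S,5S)-5,6,6-trimethyl-2-methylidenecyclohexyl]pent-2-en-1-yl phosphate | C=C1CC[C@H](C)C(C)(C)[C@H]1CC/C(C)=C/COP(=O)(OCC)OCC | intermediate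
25 | 4,4,5,5-tetramethyl-2-(propan-2-yl)-1,3,2-dioxaborolane | CC(C)B1OC(C)(C)C(C)(C)O1 | starting material
26 | lithium boronate from 25 and the (R)-1-lithioethyl benzoate | [Li+].C[C@@H]([B-]1(C(C)C)OC(C)(C)C(C)(C)O1)OC(=O)c1c(C(C)C)cc(C(C)C)cc1C(C)C | intermediate (not isolated)
27 | 4,4,5,5-tetramethyl-2-[(2S)-3-methylbutan-2-yl]-1,3,2-dioxaborolane | CC(C)[C@H](C)B1OC(C)(C)C(C)(C)O1 | intermediate
28 | 2-[(2R)-2,3-dimethylbutyl]-4,4,5,5-tetramethyl-1,3,2-dioxaborolane | CC(C)[C@H](C)CB1OC(C)(C)C(C)(C)O1 | intermediate (not isolated)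
29 | 2-[(3R)-3,4-dimethylpentyl]-4,4,5,5-tetramethyl-1,3,2-dioxaborolane | CC(C)[C@H](C)CCB1OC(C)(C)C(C)(C)O1 | intermediate
30 | lithium boronate from 29 and the (R)-1-lithioethyl benzoate | [Li+].C[C@@H]([B-]1(CC[C@@H](C)C(C)C)OC(C)(C)C(C)(C)O1)OC(=O)c1c(C(C)C)cc(C(C)C)cc1C(C)C | intermediate (not isolated)
31 | 2-[(2S,5R)-5,6-dimethylheptan-2-yl]-4,4,5,5-tetramethyl-1,3,2-dioxaborolane | CC(C)[C@H](C)CC[C@H](C)B1OC(C)(C)C(C)(C)O1 | intermediate
32 | lithium boronate from 31 and the (R)-1-lithioethyl benzoate | [Li+].C[C@@H]([B-]1([C@@H](C)CC[C@@H](C)C(C)C)OC(C)(C)C(C)(C)O1)OC(=O)c1c(C(C)C)cc(C(C)C)cc1C(C)C | intermediate (not isolated)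
33 | 4,4,5,5-tetramethyl-2-[(2S,3S,6R)-3,6,7-trimethyloctan-2-yl]-1,3,2-dioxaborolane | CC(C)[C@H](C)CC[C@H](C)[C@H](C)B1OC(C)(C)C(C)(C)O1 | intermediate
34 | 4,4,5,5-tetramethyl-2-[(2R,3S,6R)-2,3,6,7-tetramethyloctyl]-1,3,2-dioxaborolane | CC(C)[C@H](C)CC[C@H](C)[C@H](C)CB1OC(C)(C)C(C)(C)O1 | intermediate (not isolated)
35 | 4,4,5,5-tetramethyl-2-[(3R,4S,7R)-3,4,7,8-tetramethylnonyl]-1,3,2-dioxaborolane | CC(C)[C@H](C)CC[C@H](C)[C@H](C)CCB1OC(C)(C)C(C)(C)O1 | intermediate
36 | lithium boronate from 35 and the (S)-1-lithioethyl benzoate | [Li+].C[C@H]([B-]1(CC[C@@H](C)[C@@H](C)CC[C@@H](C)C(C)C)OC(C)(C)C(C)(C)O1)OC(=O)c1c(C(C)C)cc(C(C)C)cc1C(C)C | intermediate (not isolated)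
37 | 4,4,5,5-tetramethyl-2-[(2R,5R,6S,9R)-5,6,9,10-tetramethylundecan-2-yl]-1,3,2-dioxaborolane | CC(C)[C@H](C)CC[C@H](C)[C@H](C)CC[C@@H](C)B1OC(C)(C)C(C)(C)O1 | intermediate
38 | lithium boronate from 37 and 1-lithioethenyl N,N-diisopropylcarbamate | [Li+].C=C(OC(=O)N(C(C)C)C(C)C)[B-]1([C@H](C)CC[C@@H](C)[C@@H](C)CC[C@@H](C)C(C)C)OC(C)(C)C(C)(C)O1 | intermediate (not isolated)
39 | (3R,6R,7S,10R)-3,6,7,10,11-pentamethyldodec-1-en-2-yl N,N-diisopropylcarbamate | C=C(OC(=O)N(C(C)C)C(C)C)[C@H](C)CC[C@@H](C)[C@@H](C)CC[C@@H](C)C(C)C | intermediate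
40 | (3R,6R,7S,10R)-3,6,7,10,11-pentamethyldodec-1-yne | C#C[C@H](C)CC[C@@H](C)[C@@H](C)CC[C@@H](C)C(C)C | intermediate
41 | diisobutyl[(1E,3R,6R,7S,10R)-3,6,7,10,11-pentamethyldodec-1-en-1-yl]alane | CC(C)C[Al](CC(C)C)/C=C/[C@H](C)CC[C@@H](C)[C@@H](C)CC[C@@H](C)C(C)C | intermediate (not isolated)
42 | (3S,4E,6R,9R,10S,13R)-3,6,9,10,13,14-hexamethyl-3-{2-[(1S,5S)-5,6,6-trimethyl-2-methylidenecyclohexyl]ethyl}pentadeca-1,4-diene | C=C[C@@](C)(/C=C/[C@H](C)CC[C@@H](C)[C@@H](C)CC[C@@H](C)C(C)C)CC[C@H]1C(=C)CC[C@H](C)C1(C)C | target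

**Step count and risks**

Total step count: 23. Longest linear sequence: 12 steps (1, 2, 4, 5, 6, 7, 10, 11, 12, 13, 14, 23) from 2,2-dimethylcyclopentan-1-one.

Steps most likely to fail:

Step 4. The bulky chiral carbenoid may be captured too slowly by the diene, whose reacting double bond lies next to the C(CH3)2 carbon, so that carbenoid dimerisation or pyrazole formation from 7 wins. Facial discrimination may also be poor for this small, unsubstituted vinylcarbenoid. The fallback moves stereocontrol from the catalyst to a covalently bound auxiliary and uses a small, more electrophilic achiral catalyst. It sets out from 6 and 5. Ester 6 would be transesterified with the pantolactone enantiomer that gives the (1R,5S)-bicycle (Ti(OiPr)4 cat., toluene, removal of MeOH) to 4,4-dimethyl-2-oxooxolan-3-yl but-3-enoate F1. Diazo transfer (p-ABSA, DBU) would give the diazo ester F2. Adding F2 slowly to neat 5 with Rh2(O2CC7H15)4 in refluxing pentane should give the auxiliary-bearing cycloadduct F3, whose diastereomers can be separated. NaOMe in MeOH would exchange the auxiliary for methyl and return to the route at 9.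

Step 7. CO extrusion from the doubly neopentyl aldehyde may be outrun by intramolecular hydroacylation of the cis-disposed vinyl group or by migration of its double bond into conjugation. The fallback removes the formyl group before the vinyl group exists. It sets out from 11. Chemoselective acetalisation of the less hindered aldehyde (HC(OMe)3, PPTS, MeOH) would give the mono-acetal F4. Decarbonylation with RhCl(PPh3)3, with retention, would give F5. Mild acid hydrolysis (PPTS, acetone/H2O) would give the aldehyde F6. Takai methylenation as in step 6 would return to the route at 13.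

Step 23. With two large partners, SN2 may compete with SN2′ attack, the isobutyl group may transfer instead of the alkenyl group, or face selection at the quaternary carbon may be poor. The fallback sets the quaternary centre by a stereospecific epoxide opening instead. It sets out from 23 and 40. Sharpless epoxidation of 23 (Ti(OiPr)4, D-(−)-diethyl tartrate, t-BuOOH, CH2Cl2, −20 °C) would give the (2R,3R)-epoxy alcohol F7. The diethylalkynylalane made from 40 (n-BuLi, then Et2AlCl) should open F7 at the tertiary carbon with inversion to give the diol F8. NaIO4 cleavage would give the α-quaternary aldehyde F9. Wittig methylenation (Ph3P=CH2) would give the enyne F10. Dissolving-metal reduction (Na, NH3, t-BuOH, −78 °C) would reduce only the alkyne, to the E-alkene, and arrive at 42.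

Further compounds
F1 | step 4 | 4,4-dimethyl-2-oxooxolan-3-yl but-3-enoate (one enantiomer; pantolactone stereocentre left unspecified in the SMILES of F1–F3) | CC1(C)COC(=O)C1OC(=O)CC=C
F2 | step 4 | 4,4-dimethyl-2-oxooxolan-3-yl 2-diazobut-3-enoate | CC1(C)COC(=O)C1OC(=O)C(=[N+]=[N-])C=C
F3 | step 4 | 4,4-dimethyl-2-oxooxolan-3-yl (1R,5S)-5,8,8-trimethylbicyclo[3.2.1]octa-2,6-diene-2-carboxylate | CC1(C)COC(=O)C1OC(=O)C3=CC[C@@]2(C)C=C[C@@H]3C2(C)C
F4 | step 7 | methyl (4R,6R)-6-(dimethoxymethyl)-4-formyl-4,5,5-trimethylcyclohex-1-ene-1-carboxylate | COC(=O)C1=CC[C@@](C)(C=O)C(C)(C)[C@H]1C(OC)OC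
F5 | step 7 | methyl (4S,6R)-6-(dimethoxymethyl)-4,5,5-trimethylcyclohex-1-ene-1-carboxylate | COC(=O)C1=CC[C@H](C)C(C)(C)[C@H]1C(OC)OC
F6 | step 7 | methyl (4S,6R)-6-formyl-4,5,5-trimethylcyclohex-1-ene-1-carboxylate | COC(=O)C1=CC[C@H](C)C(C)(C)[C@H]1C=O
F7 | step 23 | [(2R,3R)-3-methyl-3-{2-[(1S,5S)-5,6,6-trimethyl-2-methylidenecyclohexyl]ethyl}oxiran-2-yl]methanol | OC[C@H]1O[C@]1(C)CC[C@H]2C(=C)CC[C@H](C)C2(C)C
F8 | step 23 | 1,2-diol from opening of F7 at the tertiary carbon by the alkynyl group of 40 (quaternary centre as in 42) | OC[C@@H](O)[C@@](C)(C#C[C@H](C)CC[C@@H](C)[C@@H](C)CC[C@@H](C)C(C)C)CC[C@H]1C(=C)CC[C@H](C)C1(C)C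
F9 | step 23 | α-quaternary ynal from glycol cleavage of F8 | O=C[C@@](C)(C#C[C@H](C)CC[C@@H](C)[C@@H](C)CC[C@@H](C)C(C)C)CC[C@H]1C(=C)CC[C@H](C)C1(C)C
F10 | step 23 | 4,5-didehydro analogue of 42 (alkyne in place of the E-alkene) | C=C[C@@](C)(C#C[C@H](C)CC[C@@H](C)[C@@H](C)CC[C@@H](C)C(C)C)CC[C@H]1C(=C)CC[C@H](C)C1(C)C
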